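**Assumption:** the target is taken as the achiral 1H-indole tautomer of the SMILES. The one stereocentre met on the way (C2 of indoline 11) is made racemic on purpose, because step 6 turns C2 into an sp2 carbon.

## Analysis of the target

Compound 17 is 3,4,7-tribromo-2-chloro-1H-indole, a flat indole with no stereocentre in which only C5–H, C6–H and N–H are left unsubstituted. The pyrrole ring carries two different halogens on neighbouring carbons, Cl on C2 and Br on C3, and the isomer with the two exchanged has the same formula, so each halogen must be placed by a reaction whose site is beyond doubt. An indole takes electrophiles at C3 first, and a halonium ion can attack a C3 that already bears halogen and then shift to C2; the safe order is therefore chlorine to C2 through a C2 carbanion and bromine to C3 last. The 2-chloroindole unit is hydrolysed by aqueous acid, and the three aryl bromides exchange with alkyllithiums and insert low-valent metals, so late in the route strong bases are limited to lithium amides and low-valent metal catalysts are excluded. The bromines on C4 and C7 cannot be introduced by brominating an indole, which would react at C3 and then at C5 or C6, so they have to arrive with the six-membered ring. The feature on which the plan rests is that C4–Br and C7–Br flank the C3a–C7a bond symmetrically. That edge can be the triple bond of the symmetric aryne 10, whose two ends are equivalent, so one annulation can attach N1 to C7a and C3 to C3a without any question of orientation.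

## Retrosynthetic reasoning

**C3–Br.** The last bond cut is C3–Br of 17, which leads to 16. In 16, C3 is the only free carbon of the pyrrole ring and the position an indole offers to electrophiles by itself, while the benzo ring is deactivated by two bromines. The forward step is a simple electrophilic bromination with one equivalent of an N-bromoimide.

**N1 protection and C2–Cl.** Compound 16 goes back to its N-Boc derivative 15, and cutting C2–Cl in 15 leads through the 2-lithio species 14 to 13. Chlorine cannot be brought to C2 of a neutral indole as an electrophile, because C3 would react first. As the partner of a C2 carbanion it has no other place to go. The Boc group acidifies C2–H and holds a lithium amide base, which is used because an alkyllithium would exchange the ring bromines. Exchanging a C2 carboxyl group for chlorine by ipso attack of a chloronium source, after bromination of C3, would be shorter on paper. It was set aside: attack at the brominated C3 followed by a 1,2-shift of bromine would give the isomer with the halogens interchanged. The Boc group is removed by base methanolysis, since the 2-chloroindole does not tolerate aqueous acid.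

**Aromatisation of the five-membered ring.** Compound 13 goes back to acid 12 and this to ester 11; in this direction a carboxyl group and two hydrogens return to C2 and C3. The forward reaction, an oxidative decarboxylation, lifts the indoline to the indole level and erases the stereocentre in one step. The carboxyl group thus serves twice: as the activating group of the alkene in the key step and as the leaving group for aromatisation. This path is preferred to dehydrogenation with a quinone because N-acyl indolines are sluggish in that reaction.

**Key disconnection, N1–C7a and C3–C3a.** Cutting both bonds of 11 that join the five-membered ring to the benzene ring gives aryne 10 and the dehydroamino ester 9. The cut is made here because these two bonds end on the symmetric edge, so either orientation of 9 on 10 gives the same product. Compound 9 already holds N1, C2 with its carboxyl group and C3 in the right order. The gain is one ring, two skeletal bonds and the 4,7-dibromo pattern from a symmetric piece. The forward reaction has to form the N–aryl bond first and then the C–C bond by conjugate addition of the aryl anion.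

**The aryne precursor.** Aryne 10 comes from silyl triflate 8 with fluoride. Compound 8 goes back through phenol 7 (O–S bond) to carbamate 6, then by cutting the C–Si bond to carbamate 2 and on to phenol 1. The silyl group must go to the carbon between oxygen and bromine. In 2 this is the only free position ortho to the carbamate and it is further acidified by the adjacent bromine, so a lithium amide is sufficient and no bromine is exchanged. Compounds 1 and 9 are bought; 1 carries both benzo-ring bromines from the start.

## Alternatives that were turned down

**Alternative 1:** The bonds N1–C2 and C3–Br are cut. This leads from 3,4,7-tribromo-2-chloro-1-tosylindole A1 to the open-chain sulfonamide N-[3,6-dibromo-2-(chloroethynyl)phenyl]-4-methylbenzenesulfonamide A2.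
- Forward key step: an N-bromoimide activates the chloroalkyne of A2 and the sulfonamide nitrogen closes 5-endo-dig onto the chlorine-bearing alkyne carbon. A1 then needs only N-detosylation.
- For it: the ring closure writes C2–Cl and C3–Br at once, and their positions follow from the connectivity of A2. On this point it is stronger than the chosen route, which spends steps 7 to 9 on the same task.
- Against it: A2 is a benzene with four contiguous substituents (Br, N, alkynyl, Br). Making it requires iodination between nitrogen and bromine of an aniline that prefers to react para, and a Sonogashira coupling in which zerovalent palladium must take one C–I bond and leave two C–Br bonds. The alkyne must then be chlorinated without organolithium reagents.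
- Against the key step itself: a halonium ion must engage an alkyne deactivated by chlorine and by the dibromoaryl ring, the nucleophile is a weak sulfonamide, and the new C3–Br bond forms peri to C4–Br. Simple addition across the alkyne is a likely competitor. Halocyclisation of 2-alkynyl anilides is well known, but not with 1-chloroalkynes.
- Comparison: the chosen strategy obtains the same arene pattern without selective cross-coupling, from the symmetry of 10 and the bought phenol 1, and its ring-forming step has close precedent. It pays with a longer endgame.

**Alternative 2:** The bond C5–C6 and both benzo C–Br bonds are cut. This leads from methyl 4,7-dibromo-1H-indole-2-carboxylate A3 to methyl 4,5-diethynyl-1H-pyrrole-2-carboxylate A4.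
- Forward key step: heating A4 in carbon tetrabromide A5 triggers a Bergman cycloaromatisation. The 1,4-diradical at C4 and C7 takes one bromine atom at each centre.
- For it: the benzene ring and both bromines, para to each other, arise in one event with inherent regiochemistry. At the benzo ring it is the most economical idea of all.
- Against it: the alkene of this enediyne is the C4–C5 bond of a five-membered aromatic ring, which splays the two alkynes apart and raises the barrier. At the temperature needed, a terminal diyne on an N–H pyrrole is likely to polymerise.
- Further against it: two bromine abstractions from A5 must beat hydrogen abstraction and the addition of tribromomethyl radicals to the alkynes. A4 itself needs two alkynylations of a dihalopyrrole.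
- Comparison: A3 still lacks both pyrrole halogens, so the whole endgame of ester removal, chlorination and bromination remains. The chosen strategy buys the bromines in 1, closes its ring at room temperature by an ionic path, and arrives at 11, which enters the same kind of endgame.

**Alternative 3:** The bonds C3a–C4 and C7–C7a are cut. This leads from tert-butyl cis-4,7-dibromo-2,3,3a,7a-tetrahydroindole-1-carboxylate A6 (racemic) to 2,5-dibromothiophene 1,1-dioxide A7 and tert-butyl 2,3-dihydro-1H-pyrrole-1-carboxylate A8.
- Forward key step: the electron-poor diene A7 adds to the enecarbamate A8 in a Diels–Alder reaction of inverse demand. The adduct loses its sulfonyl bridge in a cheletropic step; the cis ring fusion follows from suprafacial addition.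
- For it: two simple partners and a symmetric diene fix the bromine positions without regiochemistry. The bicyclic skeleton is reached in fewer steps than in the chosen route, which needs three steps to make 8.
- Against it: A6 lies two oxidation levels below the indole. C7a of A6 bears the nitrogen next to the C3a–H, so aromatisation of the six-membered ring can proceed by expelling the carbamate nitrogen and opening the five-membered ring. This is the usual fate of enamine adducts of thiophene dioxides.
- Further against it: A7 tends to dimerise, and the N-acyl indoline that would result from a successful dehydrogenation is slow to oxidise further and has no handle at C2.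
- Comparison: in the chosen key step the benzene ring is aromatic from the start, and the C2 carboxyl group of 11 allows the pyrrole ring to be aromatised by decarboxylation. The later halogenations would be the same in both routes.

Key step: step 4

## Route

Step 1
Reactants: 1 2,5-dibromophenol
Product: 2 2,5-dibromophenyl N-isopropylcarbamate
Conditions: iPrNCO, Et3N (cat.), CH2Cl2, rt
Reagents that add atoms: isopropyl isocyanate, CC(C)N=C=O
Why: Base-catalysed addition of the phenol O–H to the isocyanate (carbamoylation) should give the N-monoalkyl carbamate, which directs ortho-metalation in step 2 and leaves under mild base in step 3.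

Step 2
Reactants: 2 2,5-dibromophenyl N-isopropylcarbamate
Product: 6 3,6-dibromo-2-(trimethylsilyl)phenyl N-isopropylcarbamate, via N-silyl carbamate 3 (not isolated), via aryllithium 4 (not isolated), via bis-silyl carbamate 5 (not isolated)
Conditions: TBSOTf, TMEDA, Et2O, 0 °C to rt; then Me3SiCl, LiN(iPr)2 (excess), THF, −78 °C; aq NaHSO4 work-up
Reagents that add atoms: chlorotrimethylsilane, C[Si](C)(C)Cl
Why: N-Silylation masks the N–H, then directed ortho-metalation with in situ trapping follows: the only free position ortho to the carbamate lies between oxygen and bromine, so lithium diisopropylamide is strong enough and no bromine is exchanged as it would be with an alkyllithium. The chlorosilane already present should silylate aryllithium 4 before it can lose lithium bromide or shift its carbamoyl group, and the N–Si bond of 5 is hydrolysed on work-up.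

Step 3
Reactants: 6 3,6-dibromo-2-(trimethylsilyl)phenyl N-isopropylcarbamate
Product: 8 3,6-dibromo-2-(trimethylsilyl)phenyl trifluoromethanesulfonate, via 3,6-dibromo-2-(trimethylsilyl)phenol 7 (not isolated)
Conditions: DBU, Et2NH, MeCN, 40 °C; then PhNTf2, rt
Reagents that add atoms: N-phenylbis(trifluoromethanesulfonimide), O=S(=O)(N(c1ccccc1)S(=O)(=O)C(F)(F)F)C(F)(F)F
Why: Deprotonation of the carbamate N–H triggers E1cB loss of isopropyl isocyanate, which diethylamine captures as a urea, and the hindered phenoxide of 7 is O-sulfonylated in the same flask. This one-flask carbamate cleavage and triflation is the usual end of a silylaryl triflate synthesis and leaves the C–Si and C–Br bonds alone.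

Step 4
Reactants: 8 3,6-dibromo-2-(trimethylsilyl)phenyl trifluoromethanesulfonate; 9 methyl 2-[(tert-butoxycarbonyl)amino]acrylate
Product: 11 1-tert-butyl 2-methyl 4,7-dibromoindoline-1,2-dicarboxylate (racemic), via 3,6-dibromobenzyne 10 (not isolated)
Conditions: Bu4N[Ph3SiF2], THF, rt (9 in excess)
Reagents that add atoms: none
Why: Fluoride from the silicate attacks silicon in 8 and triflate leaves, so aryne 10 forms at room temperature by 1,2-elimination. The carbamate nitrogen of 9 adds to one aryne carbon, forming N1–C7a and an aryl anion on the neighbouring carbon that is stabilised inductively by the bromine beside it. This anion adds to the methylene carbon of the acrylate, the β-position of the conjugated ester, forming C3–C3a; the five-membered ring closes in the 5-endo-trig mode. The ester enolate is then protonated at C2 by the N–H of another molecule of 9 or on work-up, which creates the only stereocentre; nothing controls its configuration, so 11 should be racemic, and this is accepted because C2 becomes sp2 in step 6. The closest known reaction type is the fluoride-induced formal [3+2] annulation of arynes from silylaryl triflates with N-Boc dehydroalanine esters to indoline-2-carboxylates. The step needs the aryl anion to choose the alkene terminus over the carbamate carbonyl, which the hindered and weakly electrophilic tert-butyl carbamate secures, and it needs ring closure to outrun protonation or bromide loss, which is helped by anion and acceptor sitting on the same nitrogen. Regioselectivity does not arise because the two ends of 10 are equivalent.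

Step 5
Reactants: 11 1-tert-butyl 2-methyl 4,7-dibromoindoline-1,2-dicarboxylate (racemic)
Product: 12 4,7-dibromo-1-(tert-butoxycarbonyl)indoline-2-carboxylic acid (racemic)
Conditions: LiOH, THF/MeOH/H2O, rt; then 1 M HCl to pH 3, 0 °C
Reagents that add atoms: lithium hydroxide, [Li+].[OH-]
Why: Saponification of the methyl ester by acyl–oxygen cleavage; the N-Boc group of an indoline is stable to hydroxide at room temperature and to brief cold acidification, and epimerisation at C2 is of no consequence in a racemate.

Step 6
Reactants: 12 4,7-dibromo-1-(tert-butoxycarbonyl)indoline-2-carboxylic acid (racemic)
Product: 13 tert-butyl 4,7-dibromo-1H-indole-1-carboxylate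
Conditions: Pb(OAc)4, Cu(OAc)2 (cat.), pyridine, PhH, 80 °C
Reagents that add atoms: none
Why: Kochi-type oxidative decarboxylation: the lead carboxylate fragments with loss of CO2 to the α-amido radical, which is oxidised to the N-acyliminium ion, and loss of the C3 proton to pyridine gives the aromatic pyrrole ring. Aromatisation drives the elimination, the stereocentre disappears, and the carbamate and the aryl bromides are inert to tetravalent lead.

Step 7
Reactants: 13 tert-butyl 4,7-dibromo-1H-indole-1-carboxylate
Product: 15 tert-butyl 4,7-dibromo-2-chloro-1H-indole-1-carboxylate, via 2-lithioindole 14 (not isolated)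
Conditions: LiN(iPr)2, THF, −78 °C; then C2Cl6, −78 °C to rt
Reagents that add atoms: hexachloroethane, ClC(Cl)(Cl)C(Cl)(Cl)Cl
Why: Carbamate-directed lithiation of an N-acyl indole takes place at C2, the most acidic C–H, and the amide base leaves the C–Br bonds untouched. Chlorine transfer from hexachloroethane to 14 at −78 °C, with loss of lithium chloride and tetrachloroethene, places chlorine at C2 and nowhere else, before the Boc group can shift from nitrogen to carbon.

Step 8
Reactants: 15 tert-butyl 4,7-dibromo-2-chloro-1H-indole-1-carboxylate
Product: 16 4,7-dibromo-2-chloro-1H-indole
Conditions: K2CO3 (cat.), MeOH, rt; product used at once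
Reagents that add atoms: none
Why: Methoxide attacks the Boc carbonyl and the halogenated indolide is a good leaving group (transacylation). Base is used instead of acid because a 2-chloroindole protonated at C3 is hydrolysed to the lactam.

Step 9
Reactants: 16 4,7-dibromo-2-chloro-1H-indole
Product: 17 3,4,7-tribromo-2-chloro-1H-indole
Conditions: NBS (1 equiv), DMF, 0 °C, dark
Reagents that add atoms: N-bromosuccinimide, O=C1CCC(=O)N1Br
Why: Electrophilic aromatic bromination at C3, the only free and most nucleophilic carbon of the pyrrole ring; the dibrominated benzo ring is deactivated, and one equivalent at low temperature should prevent a second attack at C3.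

## Compound list

1 | 2,5-dibromophenol | Oc1cc(Br)ccc1Br | starting material
2 | 2,5-dibromophenyl N-isopropylcarbamate | CC(C)NC(=O)Oc1cc(Br)ccc1Br | intermediate
3 | 2,5-dibromophenyl N-(tert-butyldimethylsilyl)-N-isopropylcarbamate | CC(C)N(C(=O)Oc1cc(Br)ccc1Br)[Si](C)(C)C(C)(C)C | intermediate (not isolated)
4 | [3,6-dibromo-2-({(tert-butyldimethylsilyl)(isopropyl)carbamoyl}oxy)phenyl]lithium | CC(C)N(C(=O)Oc1c([Li])c(Br)ccc1Br)[Si](C)(C)C(C)(C)C | intermediate (not isolated)
5 | 3,6-dibromo-2-(trimethylsilyl)phenyl N-(tert-butyldimethylsilyl)-N-isopropylcarbamate | CC(C)N(C(=O)Oc1c([Si](C)(C)C)c(Br)ccc1Br)[Si](C)(C)C(C)(C)C | intermediate (not isolated)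
6 | 3,6-dibromo-2-(trimethylsilyl)phenyl N-isopropylcarbamate | CC(C)NC(=O)Oc1c([Si](C)(C)C)c(Br)ccc1Br | intermediate
7 | 3,6-dibromo-2-(trimethylsilyl)phenol | Oc1c([Si](C)(C)C)c(Br)ccc1Br | intermediate (not isolated)
8 | 3,6-dibromo-2-(trimethylsilyl)phenyl trifluoromethanesulfonate | C[Si](C)(C)c1c(Br)ccc(Br)c1OS(=O)(=O)C(F)(F)F | intermediate
9 | methyl 2-[(tert-butoxycarbonyl)amino]acrylate | C=C(NC(=O)OC(C)(C)C)C(=O)OC | starting material
10 | 3,6-dibromobenzyne (3,6-dibromo-1,2-didehydrobenzene) | BrC1=CC=C(Br)C#C1 | intermediate (not isolated)
11 | 1-tert-butyl 2-methyl 4,7-dibromoindoline-1,2-dicarboxylate (racemic) | COC(=O)C1Cc2c(Br)ccc(Br)c2N1C(=O)OC(C)(C)C | intermediate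
12 | 4,7-dibromo-1-(tert-butoxycarbonyl)indoline-2-carboxylic acid (racemic) | OC(=O)C1Cc2c(Br)ccc(Br)c2N1C(=O)OC(C)(C)C | intermediate
13 | tert-butyl 4,7-dibromo-1H-indole-1-carboxylate | CC(C)(C)OC(=O)n1ccc2c(Br)ccc(Br)c21 | intermediate
14 | tert-butyl 4,7-dibromo-2-lithio-1H-indole-1-carboxylate | CC(C)(C)OC(=O)n1c([Li])cc2c(Br)ccc(Br)c21 | intermediate (not isolated)
15 | tert-butyl 4,7-dibromo-2-chloro-1H-indole-1-carboxylate | CC(C)(C)OC(=O)n1c(Cl)cc2c(Br)ccc(Br)c21 | intermediate
16 | 4,7-dibromo-2-chloro-1H-indole | Clc1cc2c(Br)ccc(Br)c2[nH]1 | intermediate
17 | 3,4,7-tribromo-2-chloro-1H-indole | Clc1[nH]c2c(Br)ccc(Br)c2c1Br | target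

## Step count and least certain steps

Total step count: 9. Longest linear sequence: 9 steps, from 1 to 17; compound 9 is bought and enters at step 4.

**Step 4 (key step).**
Most likely failure: proton transfer to the aryl anion, from the N–H of 9, before it closes the ring; the 5-endo-trig addition is geometrically demanding and the anionic carbon is crowded by the bromine next to it, so plain N-arylation would result. A slower competing process is loss of that bromide, which would generate a second aryne and lead to oligomers. Fallback: it sets out from 8 and comes back at 13, and it forms C3–C3a by a sigmatropic shift, so that the aryl anion only has to be protonated. Aryne 10 is released from 8 with CsF in MeCN in the presence of methyl 2-(2-tosylhydrazinylidene)propanoate F1 (made from methyl pyruvate and tosylhydrazide), and N-arylation at the sulfonamide nitrogen should give methyl 2-[2-(2,5-dibromophenyl)-2-tosylhydrazinylidene]propanoate F2 after protonation of the aryl anion. BF3·OEt2 at 80 °C should then bring about Fischer indolisation of F2 by a [3,3] shift onto the only free ortho carbon and loss of ammonia, which should give methyl 4,7-dibromo-1-tosyl-1H-indole-2-carboxylate F3 as an N-sulfonyl indole. KOH in aqueous methanol at reflux should remove the ester methyl and the tosyl group to give 4,7-dibromo-1H-indole-2-carboxylic acid F4 on acidification. Protodecarboxylation with Ag2CO3 (cat.) and acetic acid in DMSO at 120 °C should give 4,7-dibromo-1H-indole F5 and Boc2O with 4-(dimethylamino)pyridine then returns to 13.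

**Step 6.**
Most likely failure: interception of the N-acyliminium ion by acetate instead of loss of the C3 proton, or stalling of the oxidation because the dibrominated ring destabilises the cation; either leaves mixtures at the N,O-acetal level. Fallback: it sets out from 12 and comes back at 13, and it makes the N,O-acetal on purpose and eliminates in a separate operation. Hofer–Moest anodic decarboxylation of 12 in methanol (graphite electrodes, NaOMe (cat.), undivided cell) should give racemic tert-butyl 4,7-dibromo-2-methoxyindoline-1-carboxylate F6 as the N,O-acetal, and pyridinium p-toluenesulfonate (cat.) in toluene at 80 °C should eliminate methanol from F6 to give 13.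

**Step 7.**
Most likely failure: competing deprotonation on the benzo ring beside a bromine, followed by migration of that bromine, or a shift of the Boc group of 14 from nitrogen to C2 before chlorine is transferred. Fallback: it sets out from 13 and comes back at 16, and it uses no carbanion. K2CO3 in methanol removes the Boc group to give 4,7-dibromo-1H-indole F7 (the same compound as F5 in the fallback for step 4), and NCS in CH2Cl2 at 0 °C should chlorinate C3 to give 4,7-dibromo-3-chloro-1H-indole F8 as the product of kinetic attack. Aqueous H3PO4 in 2-methoxyethanol at reflux should hydrolyse F8 by protonation at C3, addition of water at C2 and loss of hydrogen chloride, which gives 4,7-dibromoindolin-2-one F9 as the lactam, and POCl3 at reflux converts F9 into the 2-chloroindole 16.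

**Step 2.**
Most likely failure: loss of lithium bromide from aryllithium 4 (formation of an aryne), a shift of the carbamoyl group to carbon before silylation, or consumption of the amide base by the chlorosilane. Fallback: it sets out from 1 and comes back at 7, and so at 8. Hexamethyldisilazane, neat at 80 °C, converts 1 into (2,5-dibromophenoxy)trimethylsilane F10 with loss of ammonia. Lithium diisopropylamide in THF at −78 °C should lithiate F10 between oxygen and bromine, and an anionic 1,3 shift of silicon from oxygen to carbon (retro-Brook rearrangement) gives the lithium salt of 7, which is triflated in the same flask with PhNTf2 to 8. Silicon is delivered intramolecularly here, so the aryllithium should live for a shorter time than in step 2.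

## Further compounds

F1 | step 4 | methyl 2-(2-tosylhydrazinylidene)propanoate | CC(=NNS(=O)(=O)c1ccc(C)cc1)C(=O)OC
F2 | step 4 | methyl 2-[2-(2,5-dibromophenyl)-2-tosylhydrazinylidene]propanoate | CC(=NN(c1cc(Br)ccc1Br)S(=O)(=O)c1ccc(C)cc1)C(=O)OC
F3 | step 4 | methyl 4,7-dibromo-1-tosyl-1H-indole-2-carboxylate | COC(=O)c1cc2c(Br)ccc(Br)c2n1S(=O)(=O)c1ccc(C)cc1
F4 | step 4 | 4,7-dibromo-1H-indole-2-carboxylic acid | OC(=O)c1cc2c(Br)ccc(Br)c2[nH]1
F5 | step 4 | 4,7-dibromo-1H-indole | Brc1ccc(Br)c2[nH]ccc12
F6 | step 6 | racemic tert-butyl 4,7-dibromo-2-methoxyindoline-1-carboxylate | COC1Cc2c(Br)ccc(Br)c2N1C(=O)OC(C)(C)C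
F7 | step 7 | 4,7-dibromo-1H-indole | Brc1ccc(Br)c2[nH]ccc12
F8 | step 7 | 4,7-dibromo-3-chloro-1H-indole | Clc1c[nH]c2c(Br)ccc(Br)c12
F9 | step 7 | 4,7-dibromoindolin-2-one | O=C1Cc2c(Br)ccc(Br)c2N1
F10 | step 2 | (2,5-dibromophenoxy)trimethylsilane | C[Si](C)(C)Oc1cc(Br)ccc1Br
A1 | alternative 1 | 3,4,7-tribromo-2-chloro-1-tosylindole | Clc1n(S(=O)(=O)c2ccc(C)cc2)c2c(Br)ccc(Br)c2c1Br
A2 | alternative 1 | N-[3,6-dibromo-2-(chloroethynyl)phenyl]-4-methylbenzenesulfonamide | ClC#Cc1c(Br)ccc(Br)c1NS(=O)(=O)c1ccc(C)cc1
A3 | alternative 2 | methyl 4,7-dibromo-1H-indole-2-carboxylate | COC(=O)c1cc2c(Br)ccc(Br)c2[nH]1
A4 | alternative 2 | methyl 4,5-diethynyl-1H-pyrrole-2-carboxylate | COC(=O)c1cc(C#C)c(C#C)[nH]1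
A5 | alternative 2 | carbon tetrabromide | BrC(Br)(Br)Br
A6 | alternative 3 | tert-butyl cis-4,7-dibromo-2,3,3a,7a-tetrahydroindole-1-carboxylate (racemic, one enantiomer drawn) | O=C(OC(C)(C)C)N1CC[C@H]2[C@@H]1C(Br)=CC=C2Br
A7 | alternative 3 | 2,5-dibromothiophene 1,1-dioxide | O=S1(=O)C(Br)=CC=C1Br
A8 | alternative 3 | tert-butyl 2,3-dihydro-1H-pyrrole-1-carboxylate | O=C(OC(C)(C)C)N1CCC=C1
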